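Slowness in this flask can sit in two places, the catalyst's working round or the gas entering solution as reagent, and counting turnovers brackets the outcome without choosing between them.

- ochre: left-handed substrate 0.098 M; right-handed substrate 0.098 M; gas 4.8 mM (held); free catalyst 0.40 mM; impurity 35 µM; run made earlier
- flask: left-handed substrate 0.098 M; gas 4.8 mM (held); free catalyst 0.20 mM; impurity 35 µM; right-handed substrate 0.098 M; time 25 min

- ochre (time / min: left-handed product / %, right-handed product / %, left-handed substrate / %): 0.667: 0.3, 0.2, 49.0; 1.00: 0.9, 0.1, 48.3; 1.33: 1.3, 1.0, 48.1; 2.00: 2.8, 0, 47.8; 3.00: 3.4, 0.3, 46.0; 5.00: 6.4, 0.2, 43.1; 8.00: 10.7, 0.7, 39.5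

(readings scatter by 0.5 percentage points)

- free catalyst is single-handed; left-handed substrate and right-handed substrate are mirror images of each other, charged as a racemate, each of them at the stated concentration
- at the start none of reagent is dissolved
- what may be going on: free catalyst + right-handed substrate <-> catalyst intermediate B; free catalyst + left-handed substrate <-> catalyst intermediate A; reagent + catalyst intermediate A -> free catalyst + left-handed product; gas <-> reagent; reagent + catalyst intermediate B -> free catalyst + right-handed product; free catalyst + impurity -> spent catalyst; left-handed substrate <-> right-handed substrate
- an excess is the difference of the two amounts in percent of their sum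
- an excess is below zero if the other one leads
- no earlier run changes the charge of free catalyst; that part of a forecast is a guess

- excess of left-handed product over right-handed product in the product at 2.5 min
- excess of left-handed product over right-handed product in the product at 25 min
- part of the left-handed substrate and right-handed substrate charged together that has reacted at 25 min

Take the working catalyst as free catalyst charged minus impurity charged, one catalyst lost per impurity: 0.365 mM in the ochre run, 0.165 mM in the flask. The turnover frequency N is product of both hands formed per working catalyst per minute; the ochre readings at 8.00 min give N = 7.65 min⁻¹.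

The lower bound keeps N unchanged, since a smaller working charge draws reagent more slowly and reagent stands no lower. That estimate gives 16.1% reacted at 25 min.

From above, consuming the whole charge would need N = 47.5 min⁻¹. The ochre run tightens this: a smaller working charge takes no more reagent from the same gas, so the ochre product rate, read from readings that run nearly straight up to 8.00 min and carried on to 25 min, is taken as the ceiling. It gives 35.6% reacted, or N = 16.9 min⁻¹. No earlier run changes the charge of free catalyst, so the reckoning stops there.

The excess reads 87.7% at 8.00 min in the ochre run, resting on a right-handed product of 0.7% against a scatter of 0.5 percentage points.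

The forecast gives 88%, 85% and 17%, calls “the upper range is wide”, and its conversion stands inside the bracket, above the lower bound and below the upper.

The flask gives excesses of 93.9% at 2.5 min and 92.5% at 25 min, and 30.5% reacted, a conversion inside the bracket, with N = 14.5 min⁻¹ on average over the 25 min.

    free catalyst + right-handed substrate ⇌ catalyst intermediate B (K = 6.30 M⁻¹, k = 200 M⁻¹ s⁻¹)
    free catalyst + left-handed substrate ⇌ catalyst intermediate A (K = 94.0 M⁻¹, k = 800 M⁻¹ s⁻¹)
    reagent + catalyst intermediate A → free catalyst + left-handed product (k = 170 M⁻¹ s⁻¹)
    gas ⇌ reagent, rate k4*(csat - [reagent]) (kL = 0.0130 s⁻¹)
    reagent + catalyst intermediate B → free catalyst + right-handed product (k = 76.0 M⁻¹ s⁻¹)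
    free catalyst + impurity → spent catalyst (k = 250 M⁻¹ s⁻¹)
    left-handed substrate ⇌ right-handed substrate (k = 4.90 × 10⁻⁴ s⁻¹)

The neighbour flask, charged with 1.2 × 10⁻⁴ M of free catalyst, has a working charge of 0.0850 mM. The same count puts it between 8.30% and 35.6% reacted, or N between 7.65 min⁻¹ and 32.9 min⁻¹. It gives 23.6%, so N = 21.7 min⁻¹ on average, with excesses of 93.9% at 2.5 min and 92.9% at 25 min. At 25.0 min its reagent stands at 0.00250 M, against 0.00176 M in the flask.

The numbers in the tables are simulated with constants of no real substance; the scatter is artificial.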